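Gravicycle has one stereocentre, the benzylic carbinol on ring B, and an unfunctionalised thirteen-carbon bridge from that carbon to ring A. The plan cuts this bridge in its middle, between the seventh carbon counted from ring A and the sixth counted from the carbinol, where both atoms are plain methylenes remote from every functional group. Ring-closing olefin metathesis of a diaryl ether diene, oct-7-enyl on ring A and (R)-1-hydroxyoct-7-enyl on ring B, closes the 22-membered meta,para-bridged macrocycle in one operation; one hydrogenation then saturates the olefin and frees the three phenols. The diene comes from an Ullmann ether coupling and a catalytic enantioselective alkylzinc addition.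

Key step: step 6

Remark: compounds 1, 3, 6 and 9 are taken as purchasable. Compound 13 is drawn as the E olefin; an E/Z mixture is expected and is of no consequence because step 7 saturates the olefin.

Step 1
Reactants: 1 3-bromo-5-iodophenol
Product: 2 1-(benzyloxy)-3-bromo-5-iodobenzene
Conditions: BnBr, K2CO3, DMF, rt
Reagents that add atoms: benzyl bromide, BrCc1ccccc1
Why: Williamson ether synthesis, in which the phenoxide formed with K2CO3 displaces bromide from benzyl bromide and the benzyl ether masks the ring A phenol until the final hydrogenolysis.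

Step 2
Reactants: 3 8-bromooct-1-ene; 2 1-(benzyloxy)-3-bromo-5-iodobenzene
Product: 5 1-(benzyloxy)-3-bromo-5-(oct-7-en-1-yl)benzene, via oct-7-enylzinc bromide 4 (not isolated)
Conditions: 3, Zn dust, I2 (5 mol%), DMA, 80 °C; then 2, PdCl2(dppf) (3 mol%), THF/DMA, rt to 40 °C
Reagents that add atoms: none
Why: Negishi coupling, in which zinc inserts into the primary C–Br bond of 3, zerovalent palladium adds to the C–I bond of 2 far faster than to its C–Br bond, and the wide-bite-angle dppf ligand favours reductive elimination over β-hydride elimination, so the aryl bromide is kept for step 4.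

Step 3
Reactants: 6 3,4,5-tris(benzyloxy)benzaldehyde
Product: 7 3,5-bis(benzyloxy)-4-hydroxybenzaldehyde
Conditions: MgBr2·OEt2 (3 equiv), toluene/Et2O, reflux; then 1 M HCl
Reagents that add atoms: none
Why: Regioselective Lewis acid-mediated ether cleavage (the benzyl counterpart of the selective 4-demethylation of 3,4,5-trimethoxybenzoyl compounds), in which the central benzyloxy group, twisted out of the ring plane by its two neighbours and chelated by magnesium together with a flanking oxygen, loses its benzyl group to bromide and leaves the phenoxide stabilised by the para formyl group.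

Step 4
Reactants: 7 3,5-bis(benzyloxy)-4-hydroxybenzaldehyde; 5 1-(benzyloxy)-3-bromo-5-(oct-7-en-1-yl)benzene
Product: 8 3,5-bis(benzyloxy)-4-[3-(benzyloxy)-5-(oct-7-en-1-yl)phenoxy]benzaldehyde
Conditions: CuI (10 mol%), picolinic acid (20 mol%), K3PO4 (2 equiv), DMSO, 90 °C
Reagents that add atoms: none
Why: Ullmann-type diaryl ether synthesis, in which the copper phenoxide of 7, carried by the picolinate ligand that suits phenols with two ortho substituents, couples with the unhindered aryl bromide 5, while the non-enolisable aldehyde, the benzyl ethers and the terminal olefin are inert to K3PO4 in DMSO.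

Step 5
Reactants: 9 7-bromohept-1-ene; 8 3,5-bis(benzyloxy)-4-[3-(benzyloxy)-5-(oct-7-en-1-yl)phenoxy]benzaldehyde
Product: 12 (R)-1-{3,5-bis(benzyloxy)-4-[3-(benzyloxy)-5-(oct-7-en-1-yl)phenoxy]phenyl}oct-7-en-1-ol, via hept-6-enylmagnesium bromide 10 (not isolated), via di(hept-6-enyl)zinc 11 (not isolated)
Conditions: 9 (2.4 equiv), Mg, Et2O; ZnCl2 (1.2 equiv), then 1,4-dioxane, filtration; then 8, Ti(OiPr)4 (1.2 equiv), Ti(OiPr)2[(4S,5S)-TADDOLate] (0.2 equiv; TADDOL = 2,2-dimethyl-α,α,α′,α′-tetraphenyl-1,3-dioxolane-4,5-dimethanol), toluene, −25 °C; aq. HCl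
Reagents that add atoms: none
Why: Titanium TADDOLate-catalysed enantioselective addition of a dialkylzinc made in situ from the Grignard reagent, in which dioxane precipitates the magnesium halides so that no racemic background addition occurs and the (S,S)-TADDOLate complex, whose (R,R) enantiomer directs alkyl transfer to the Si face of aromatic aldehydes, should deliver the hept-6-enyl group to the Re face of the formyl group of 8 and so set the (R) carbinol centre (to be confirmed by Mosher ester analysis).

Step 6
Reactants: 12 (R)-1-{3,5-bis(benzyloxy)-4-[3-(benzyloxy)-5-(oct-7-en-1-yl)phenoxy]phenyl}oct-7-en-1-ol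
Product: 13 tri-O-benzyl-7,8-didehydrogravicycle: the 22-membered macrocycle in which the chain carbon of ring A and the (R) carbinol carbon on ring B are joined by (CH2)6–CH=CH–(CH2)5, with benzyl ethers on the ring A phenol and on both ring B phenols
Conditions: second-generation Grubbs catalyst RuCl2(=CHPh)(H2IMes)(PCy3) (10 mol%, in portions), 1,4-benzoquinone (20 mol%), CH2Cl2 (1 mM), reflux
Reagents that add atoms: none
Why: The ruthenium benzylidene exchanges with one terminal olefin of 12 to give a chain-end alkylidene, which adds to the second terminal olefin in a [2+2] cycloaddition; cycloreversion of the ruthenacyclobutane forms the double bond between C7 of the ring A chain and C7 of the carbinol chain, and loss of ethene makes the closure irreversible. The closest known reaction type is the macrocyclic ring-closing olefin metathesis of α,ω-dienes used for cyclophane and macrolide rings. The one ring closed is the 22-membered meta,para-bridged diaryl ether macrocycle, formed by end-to-end closure of the two chain termini with both olefinic carbons ending up in the ring. No stereocentre is created: the carbinol centre is six atoms from the reacting olefin and is untouched, and the geometry of the new olefin does not matter because step 7 saturates it. The step needs cyclisation to win over acyclic diene metathesis oligomerisation and needs the olefins not to migrate: high dilution with portionwise catalyst addition secures the first, the two unhindered monosubstituted olefins far from any coordinating group make initiation and closure fast, the bent diaryl ether hinge keeps the chain ends within reach, and 1,4-benzoquinone quenches ruthenium hydrides that would cause migration and ring contraction.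

Step 7
Reactants: 13 tri-O-benzyl-7,8-didehydrogravicycle
Product: 14 gravicycle
Conditions: H2 (1 atm), Pd/C (10%), EtOAc, rt, stopped when hydrogen uptake ends
Reagents that add atoms: none
Why: Heterogeneous catalytic hydrogenation combined with hydrogenolysis, in which the disubstituted olefin is saturated and the three aryl benzyl ethers are cleaved on palladium under neutral conditions that cleave a free secondary benzylic alcohol much more slowly (as in the final debenzylation of arylethanolamine drugs), so the (R) carbinol centre should be kept.

Compound list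
1 | 3-bromo-5-iodophenol | Oc1cc(Br)cc(I)c1 | starting material
2 | 1-(benzyloxy)-3-bromo-5-iodobenzene | Brc1cc(I)cc(OCc2ccccc2)c1 | intermediate
3 | 8-bromooct-1-ene | C=CCCCCCCBr | starting material
4 | oct-7-enylzinc bromide | C=CCCCCCC[Zn]Br | intermediate
5 | 1-(benzyloxy)-3-bromo-5-(oct-7-en-1-yl)benzene | C=CCCCCCCc1cc(Br)cc(OCc2ccccc2)c1 | intermediate
6 | 3,4,5-tris(benzyloxy)benzaldehyde | O=Cc1cc(OCc2ccccc2)c(OCc2ccccc2)c(OCc2ccccc2)c1 | starting material
7 | 3,5-bis(benzyloxy)-4-hydroxybenzaldehyde | O=Cc1cc(OCc2ccccc2)c(O)c(OCc2ccccc2)c1 | intermediate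
8 | 3,5-bis(benzyloxy)-4-[3-(benzyloxy)-5-(oct-7-en-1-yl)phenoxy]benzaldehyde | O=Cc1cc(OCc2ccccc2)c(Oc2cc(CCCCCCC=C)cc(OCc3ccccc3)c2)c(OCc2ccccc2)c1 | intermediate
9 | 7-bromohept-1-ene | C=CCCCCCBr | starting material
10 | hept-6-enylmagnesium bromide | C=CCCCCC[Mg]Br | intermediate
11 | di(hept-6-enyl)zinc | C=CCCCCC[Zn]CCCCCC=C | intermediate
12 | (R)-1-{3,5-bis(benzyloxy)-4-[3-(benzyloxy)-5-(oct-7-en-1-yl)phenoxy]phenyl}oct-7-en-1-ol | O[C@H](CCCCCC=C)c1cc(OCc2ccccc2)c(Oc2cc(CCCCCCC=C)cc(OCc3ccccc3)c2)c(OCc2ccccc2)c1 | intermediate
13 | tri-O-benzyl-7,8-didehydrogravicycle (R carbinol, E olefin drawn) | O(Cc1ccccc1)c1cc2cc(c1)Oc1c(OCc3ccccc3)cc(cc1OCc1ccccc1)[C@H](O)CCCCC/C=C/CCCCCC2 | intermediate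
14 | gravicycle | Oc1cc2cc(c1)Oc1c(O)cc(cc1O)[C@H](O)CCCCCCCCCCCCC2 | target

Total step count: 7. Longest linear sequence: 6 steps (steps 1, 2, 4, 5, 6, 7).

Steps most likely to fail

Step 4. The phenoxide of 7 is hindered by two ortho benzyloxy groups and weakened by the para formyl group. C–O bond formation may therefore be slow, and protodebromination of 5 or base-induced degradation of the aldehyde at 90 °C may take over. The fallback sets out from 5. Bromine–lithium exchange (n-BuLi, THF, −78 °C), quench with B(OiPr)3 and acidic work-up should give [3-(benzyloxy)-5-(oct-7-en-1-yl)phenyl]boronic acid F1. A Chan–Lam–Evans oxidative coupling of this boronic acid with phenol 7 (Cu(OAc)2, pyridine, 4 Å molecular sieves, CH2Cl2, air, rt) runs at room temperature, accepts phenols with two ortho substituents, and comes back to the route at 8.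

Step 3. Regiocontrol may be lost through cleavage of a 3-O-benzyl group, or cleavage may run on to diols. The fallback sets out from 6 and fixes the regiochemistry by orthogonal protecting groups instead of a selective cleavage. Exhaustive debenzylation (BCl3, pentamethylbenzene, CH2Cl2, −78 °C) should give 3,4,5-trihydroxybenzaldehyde F2, which can also be bought. Monoalkylation of the most acidic hydroxyl, the one para to the formyl group (allyl bromide 1 equiv, NaHCO3, DMF), should give 4-(allyloxy)-3,5-dihydroxybenzaldehyde F3. Benzylation (BnBr, K2CO3, DMF) should give 4-(allyloxy)-3,5-bis(benzyloxy)benzaldehyde F4. Palladium-catalysed deallylation (Pd(PPh3)4, K2CO3, MeOH) comes back to the route at 7.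

Step 5. Facial selectivity may be poor if magnesium salts are carried into the addition and cause a racemic background reaction, and β-hydride transfer from the alkylzinc may reduce the aldehyde. The fallback sets out from 8. Addition of Grignard reagent 10 (THF, −78 °C) should give racemic 1-{3,5-bis(benzyloxy)-4-[3-(benzyloxy)-5-(oct-7-en-1-yl)phenoxy]phenyl}oct-7-en-1-ol F5. Dess–Martin periodinane oxidation (CH2Cl2, rt) should give 1-{3,5-bis(benzyloxy)-4-[3-(benzyloxy)-5-(oct-7-en-1-yl)phenoxy]phenyl}oct-7-en-1-one F6. Asymmetric transfer hydrogenation (RuCl[(R,R)-TsDPEN](p-cymene), HCO2H/Et3N, rt) reduces aryl alkyl ketones to (R) carbinols with this ligand, leaves isolated olefins untouched, and comes back to the route at 12.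

Further compounds
F1 | step 4 | [3-(benzyloxy)-5-(oct-7-en-1-yl)phenyl]boronic acid | C=CCCCCCCc1cc(B(O)O)cc(OCc2ccccc2)c1
F2 | step 3 | 3,4,5-trihydroxybenzaldehyde | O=Cc1cc(O)c(O)c(O)c1
F3 | step 3 | 4-(allyloxy)-3,5-dihydroxybenzaldehyde | O=Cc1cc(O)c(OCC=C)c(O)c1
F4 | step 3 | 4-(allyloxy)-3,5-bis(benzyloxy)benzaldehyde | O=Cc1cc(OCc2ccccc2)c(OCC=C)c(OCc2ccccc2)c1
F5 | step 5 | racemic 1-{3,5-bis(benzyloxy)-4-[3-(benzyloxy)-5-(oct-7-en-1-yl)phenoxy]phenyl}oct-7-en-1-ol | OC(CCCCCC=C)c1cc(OCc2ccccc2)c(Oc2cc(CCCCCCC=C)cc(OCc3ccccc3)c2)c(OCc2ccccc2)c1
F6 | step 5 | 1-{3,5-bis(benzyloxy)-4-[3-(benzyloxy)-5-(oct-7-en-1-yl)phenoxy]phenyl}oct-7-en-1-one | O=C(CCCCCC=C)c1cc(OCc2ccccc2)c(Oc2cc(CCCCCCC=C)cc(OCc3ccccc3)c2)c(OCc2ccccc2)c1
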